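Assumption: the target has no stereocentre or stereoaxis, so it is achiral and is made exactly as drawn; no enantiocontrol is needed.

**Retrosynthetic overview**
- The last two C–Br bonds come from electrophilic bromination of a monobromocatechol, whose free positions are both ortho to a phenolic OH.
- The monobromocatechol comes from the para-substituted phenol. The key C–O bond is made by ortho-oxygenation with pentavalent iodine, and the resulting o-quinone is captured by HBr in the same flask, which also makes the first C–Br bond (new step).
- The phenol comes from a C–S disconnection: 4-hydroxybenzyl alcohol plus sodium methanesulfinate.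
- No ring is formed; the benzene ring of the starting alcohol is carried through all three steps.

**Route**

Step 1
Reactants: 1 4-hydroxybenzyl alcohol; 2 sodium methanesulfinate (MeSO2Na)
Product: 3 4-[(methylsulfonyl)methyl]phenol
Conditions: MeSO2Na (2 equiv), AcOH–H2O (1:1), 80 °C, 3 h, 1 added slowly
Reagents that add atoms: none
Why: Acid-promoted SN1-type benzylic substitution, in which the para-hydroxyl lets the benzylic C–OH ionise, the soft sulfinate captures the cation at sulfur, and any O-bound sulfinate ester or benzylic acetate re-ionises while the sulfone does not, so the mixture funnels to 3; no stereocentre is formed.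

Step 2
Reactants: 3 4-[(methylsulfonyl)methyl]phenol
Product: 5 4-bromo-5-[(methylsulfonyl)methyl]benzene-1,2-diol, via o-quinone 4 (not isolated)
Conditions: IBX (1.0 equiv), DMF, 0 °C to rt, 1 h; then cannulated into 48% aq HBr (5 equiv), −10 to 0 °C, 30 min
Reagents that add atoms: 2-iodoxybenzoic acid (IBX), OI1(=O)OC(=O)c2ccccc12; hydrogen bromide, Br
Why: Proposed new method: an untested one-flask oxygenative hydrobromination of a phenol, in which the phenol binds the pentavalent iodine of IBX and oxygen is delivered intramolecularly to one of the two equivalent ortho carbons, releasing o-quinone 4 and 2-iodobenzoic acid (monovalent iodine); instead of the usual reductive quench, HBr protonates 4, bromide adds 1,4 at C5 and enolisation gives catechol 5, so bromide acts as both the reducing equivalent and the first ring bromine; the halogen raises the quinone/catechol potential, so 5 should not be re-oxidised by remaining 4, and any regioisomeric or over-brominated adduct converges on the same product in step 3; the closest known reactions are IBX ortho-oxygenation of phenols followed by Na2S2O4 reduction to catechols, and the classical hydrohalogenation of quinones; no stereocentre is formed.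

Step 3
Reactants: 5 4-bromo-5-[(methylsulfonyl)methyl]benzene-1,2-diol
Product: 7 3,4,6-tribromo-5-[(methylsulfonyl)methyl]benzene-1,2-diol, via dibromocatechol 6 (not isolated)
Conditions: Br2 (2.3 equiv), AcOH, rt to 50 °C, dark, 4 h; aq NaHSO3 quench
Reagents that add atoms: bromine, BrBr
Why: Electrophilic aromatic bromination, in which each of the two remaining ring positions is ortho to a free phenolic OH and is substituted without a catalyst (the less hindered C3 first, then C6), as in the perbromination of catechols, while the sulfone and its benzylic CH2 are inert to ionic bromine in the dark; no stereocentre is formed.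

**Compound list**
1 | 4-hydroxybenzyl alcohol [4-(hydroxymethyl)phenol] | OCc1ccc(O)cc1 | starting material
2 | sodium methanesulfinate (MeSO2Na) | CS(=O)[O-].[Na+] | starting material
3 | 4-[(methylsulfonyl)methyl]phenol | CS(=O)(=O)Cc1ccc(O)cc1 | intermediate
4 | 4-[(methylsulfonyl)methyl]cyclohexa-3,5-diene-1,2-dione (o-quinone, not isolated) | CS(=O)(=O)CC1=CC(=O)C(=O)C=C1 | intermediate
5 | 4-bromo-5-[(methylsulfonyl)methyl]benzene-1,2-diol | CS(=O)(=O)Cc1cc(O)c(O)cc1Br | intermediate
6 | 3,4-dibromo-5-[(methylsulfonyl)methyl]benzene-1,2-diol (not isolated) | CS(=O)(=O)Cc1cc(O)c(O)c(Br)c1Br | intermediate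
7 | 3,4,6-tribromo-5-[(methylsulfonyl)methyl]benzene-1,2-diol (= 2,3,6-tribromo-4,5-dihydroxybenzyl methyl sulfone) | CS(=O)(=O)Cc1c(Br)c(O)c(O)c(Br)c1Br | target

**Step count**
Total steps: 3. Longest linear sequence: 3.

**Steps most likely to fail, with fallbacks**

Step 2 (the proposed new step) is the most likely to fail. Phenol 3 is slightly electron-poor, so oxygenation may be slow. Quinone 4 carries an acidic CH2SO2Me group and may tautomerise to a quinone methide before bromide adds. The bromide capture may also be unclean. The fallback uses known chemistry and makes the C–O bond by aryl migration instead of oxygen transfer from iodine. It sets out from 3: ortho-formylation with MgCl2, Et3N and paraformaldehyde in refluxing MeCN gives 2-hydroxy-5-[(methylsulfonyl)methyl]benzaldehyde F1. Dakin oxidation (30% H2O2, aq NaOH, 0 °C to rt, then acid) gives 4-[(methylsulfonyl)methyl]benzene-1,2-diol F2 with loss of formate. Exhaustive bromination of F2 (Br2, 3.3 equiv, AcOH, rt to 50 °C) fills all three ring positions, and the fallback comes back to the route at 7.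

Step 1 is the next risk. In hot acid, 1 can self-condense to diarylmethane oligomers faster than the sulfinate captures it. The fallback makes the C–S bond at the sulfide oxidation level under basic conditions, where the thiolate is a much faster trap. It sets out from 1: NaSMe (1.5 equiv) in H2O–EtOH at reflux gives 4-[(methylsulfanyl)methyl]phenol F3. Oxidation of the sulfide with 30% H2O2 (2.5 equiv) in AcOH at 50 °C then gives the sulfone, and the fallback comes back to the route at 3.

Step 3 is the least risky. The last bromination at C6, flanked by OH and CH2SO2Me, may stall at 6, or partial oxidation may give dark quinone/quinhydrone mixtures. The fallback moves from electrophilic substitution to the quinone manifold. It sets out from 5: excess Br2 (5–6 equiv) in AcOH–H2O at 60 °C acts as both oxidant and brominating agent. The partly brominated catechol is oxidised to its o-quinone, which takes up bromine by addition and loss of HBr, ending at 3,4,6-tribromo-5-[(methylsulfonyl)methyl]cyclohexa-3,5-diene-1,2-dione F4. Reduction of F4 with Na2S2O4 in H2O/EtOAc at rt gives the catechol, and the fallback comes back to the route at 7.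

**Further compounds**
F1 | step 2 | 2-hydroxy-5-[(methylsulfonyl)methyl]benzaldehyde | CS(=O)(=O)Cc1ccc(O)c(C=O)c1
F2 | step 2 | 4-[(methylsulfonyl)methyl]benzene-1,2-diol | CS(=O)(=O)Cc1ccc(O)c(O)c1
F3 | step 1 | 4-[(methylsulfanyl)methyl]phenol | CSCc1ccc(O)cc1
F4 | step 3 | 3,4,6-tribromo-5-[(methylsulfonyl)methyl]cyclohexa-3,5-diene-1,2-dione | CS(=O)(=O)CC1=C(Br)C(=O)C(=O)C(Br)=C1Br
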